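The route rests on disconnecting the bond from the quaternary carbon C9a (dibenzofuran numbering) to the β-carbon of the (Z)-acrylamide. The feature exploited: the dihydrofuran oxygen O5 sits on arene carbon C4a, ortho to C9b, which carries C9a. As its (Z)-3-iodoacrylate ester, this phenol oxygen holds the alkenyl carbon over C9a of a 1-arylcyclohexene precursor. One asymmetric intramolecular Heck reaction closes a seven-membered aryl lactone, forms the bond, locks the cis alkene and sets C9a. The lactone is a latent active ester: the liberated terminal amine opens it (ring expansion to the 20-membered lactam) and the freed phenoxide closes the dihydrofuran ring by oxa-Michael addition.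

Key step: step 6

Labels used below (dibenzofuran numbering of the core): O5; C5a = O-bearing CH; C6; C7 = carbinol carbon; C8; C9; C9a = quaternary carbon; C9b, C1–C4, C4a = benzo ring (C2 carries the cinnamoyl arm, C4a carries O5); Cα/Cβ = acrylamide carbons, Cβ bonded to C9a.

Remark on the chemistry: amine 2 is assumed to be a purchasable, regiodefined di-Boc-spermidine. The sense of induction of (R)-BINAP in step 6 is assigned by analogy; the antipodal ligand would be used if it proved opposite.

Step 1
Reactants: 1 propiolic acid; 2 tert-butyl N-(3-aminopropyl)-N-[4-(tert-butoxycarbonylamino)butyl]carbamate (N4,N8-di-Boc-spermidine, free N1H2)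
Product: 3 N1-propioloyl-N4,N8-di-Boc-spermidine
Conditions: DCC, CH2Cl2, −10 → 0 °C (acid pre-activated, amine added slowly)
Reagents that add atoms: none
Why: Carbodiimide amide coupling of the only free (primary) amine; low temperature and pre-activation suppress aza-Michael addition to the ynoate.

Step 2
Reactants: 3 N1-propioloyl-N4,N8-di-Boc-spermidine; 4 2-bromo-4-iodophenol
Product: 5 3-(3-bromo-4-hydroxyphenyl)propiolamide of di-Boc-spermidine
Conditions: PdCl2(PPh3)2 (3 mol %), CuI (5 mol %), Et3N, THF, rt
Reagents that add atoms: none
Why: Sonogashira coupling; zerovalent palladium inserts far faster into C–I than into C–Br, so the bromide ortho to the free phenol is kept for step 3.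

Step 3
Reactants: 5 bromophenol ynamide; 6 2-(1,4-dioxaspiro[4.5]dec-7-en-8-yl)-4,4,5,5-tetramethyl-1,3,2-dioxaborolane
Product: 7 3-[4-hydroxy-3-(1,4-dioxaspiro[4.5]dec-7-en-8-yl)phenyl]propiolamide of di-Boc-spermidine
Conditions: PdCl2(dppf) (5 mol %), K2CO3, 1,4-dioxane/H2O (5:1), 80 °C
Reagents that add atoms: none
Why: Suzuki–Miyaura coupling of an aryl bromide with an alkenyl boronate installs the future cyclohexane ring (C9a=C5a alkene, C7 masked as ethylene ketal) ortho to the phenol; ketal, Boc groups and the aryl ynamide tolerate aqueous carbonate.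

Step 4
Reactants: 7 aryl ynamide
Product: 8 (Z)-3-[4-hydroxy-3-(1,4-dioxaspiro[4.5]dec-7-en-8-yl)phenyl]acrylamide of di-Boc-spermidine
Conditions: H2 (1 atm), Pd/CaCO3 poisoned with Pb(OAc)2 (Lindlar catalyst), quinoline, EtOAc, rt
Reagents that add atoms: none
Why: Lindlar semihydrogenation delivers both hydrogens syn to the alkyne and gives the (Z)-cinnamamide; the trisubstituted styrenyl alkene is not reduced on the poisoned catalyst.

Step 5
Reactants: 8 (Z)-cinnamamide phenol; 9 (Z)-3-iodoacrylic acid
Product: 10 aryl (Z)-3-iodoacrylate of 8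
Conditions: DCC, DMAP (5 mol %), CH2Cl2, −10 → 0 °C
Reagents that add atoms: none
Why: Steglich esterification of the only hydroxyl group; at low temperature the (Z)-iodoalkene geometry is retained and the amide and carbamate N–H groups are not acylated.

Step 6
Reactants: 10 aryl (Z)-3-iodoacrylate
Product: 11 (S)-spiro lactone: C9a is the spiro atom shared by the seven-membered (Z)-enoate aryl lactone (1-benzoxepin-2-one) and the cyclohexene ring (C5a=C6, C7 ethylene ketal)
Conditions: Pd2(dba)3 (5 mol %), (R)-BINAP (12 mol %), Ag3PO4 (2 equiv), DMA (0.02 M), 70 °C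
Reagents that add atoms: none
Why: Zerovalent palladium inserts into the alkenyl C–I bond with retention of the Z geometry, Ag3PO4 abstracts iodide, and the cationic (BINAP)Pd–alkenyl adds syn across the twisted styrenyl C9a=C5a bond, delivering Cβ to C9a; the C5a–Pd species can only undergo syn β-hydride elimination toward C6, which gives the C5a=C6 allylic ketal. The closest known reaction type is the cationic asymmetric intramolecular Heck cyclisation that builds benzylic all-carbon quaternary centres. One ring is closed, the seven-membered aryl lactone, in the 7-exo-trig mode, and its ring size locks the enoate as the cis alkene. The single new stereocentre C9a is set by the chiral diphosphine, which selects the alkene face in the migratory insertion. The step needs exo rather than 8-endo insertion (secured by the short O5–C(=O) tether and the preference for the smaller ring), cyclisation rather than intermolecular Heck coupling at the cinnamamide (secured by dilution and proximity) and no Z-to-E leakage (only the Z-alkenylpalladium can reach C9a).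

Step 7
Reactants: 11 (S)-spiro lactone
Product: 14 cis-fused macrocyclic keto lactam (5aR,9aS), via amino enone lactone 12 (not isolated), via phenol enone macrolactam 13 (not isolated)
Conditions: TFA/H2O (19:1), 0 °C → rt; evaporate; then slow addition to i-Pr2NEt, MeCN (0.5 mM final), rt
Reagents that add atoms: water, O
Why: Acidolysis removes both Boc groups and hydrolyses the allylic ketal to the enone; on neutralisation the primary amine opens the strained aryl lactone (active-ester aminolysis as transacylative ring expansion from 7 to 20 members, favoured over attack by the more hindered central NH), and the released phenoxide adds 5-exo-trig to the enone (oxa-Michael) from the only face its tether allows, which forces the cis ring fusion and sets C5a from C9a.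

Step 8
Reactants: 14 macrocyclic keto lactam
Product: 15 target CNP0243477.1 (5aR,7R,9aS)
Conditions: LiBH(s-Bu)3 (L-Selectride, 4 equiv), THF, −78 °C; MeOH quench
Reagents that add atoms: none
Why: Substrate-controlled ketone reduction with a bulky hydride, which should attack the cyclohexanone from the face away from the C5a–O5 bond and the arene and so give the C7 alcohol cis to O5, as is typical for cis-fused hydrodibenzofuranones; prior N–H deprotonation of the secondary amides protects the two (Z)-acrylamides from conjugate reduction.

Compound list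
1 | propiolic acid | C#CC(=O)O | starting material
2 | tert-butyl N-(3-aminopropyl)-N-[4-(tert-butoxycarbonylamino)butyl]carbamate | NCCCN(C(=O)OC(C)(C)C)CCCCNC(=O)OC(C)(C)C | starting material
3 | N1-propioloyl-N4,N8-di-Boc-spermidine | C#CC(=O)NCCCN(C(=O)OC(C)(C)C)CCCCNC(=O)OC(C)(C)C | intermediate
4 | 2-bromo-4-iodophenol | Oc1ccc(I)cc1Br | starting material
5 | 3-(3-bromo-4-hydroxyphenyl)propiolamide of di-Boc-spermidine | Oc1ccc(C#CC(=O)NCCCN(C(=O)OC(C)(C)C)CCCCNC(=O)OC(C)(C)C)cc1Br | intermediate
6 | 2-(1,4-dioxaspiro[4.5]dec-7-en-8-yl)-4,4,5,5-tetramethyl-1,3,2-dioxaborolane | CC1(C)OB(OC1(C)C)C1=CCC2(CC1)OCCO2 | starting material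
7 | 3-[4-hydroxy-3-(1,4-dioxaspiro[4.5]dec-7-en-8-yl)phenyl]propiolamide of di-Boc-spermidine | Oc1ccc(C#CC(=O)NCCCN(C(=O)OC(C)(C)C)CCCCNC(=O)OC(C)(C)C)cc1C1=CCC2(CC1)OCCO2 | intermediate
8 | (Z)-3-[4-hydroxy-3-(1,4-dioxaspiro[4.5]dec-7-en-8-yl)phenyl]acrylamide of di-Boc-spermidine | Oc1ccc(/C=C\C(=O)NCCCN(C(=O)OC(C)(C)C)CCCCNC(=O)OC(C)(C)C)cc1C1=CCC2(CC1)OCCO2 | intermediate
9 | (Z)-3-iodoacrylic acid | OC(=O)/C=C\I | starting material
10 | aryl (Z)-3-iodoacrylate of 8 | I/C=C\C(=O)Oc1ccc(/C=C\C(=O)NCCCN(C(=O)OC(C)(C)C)CCCCNC(=O)OC(C)(C)C)cc1C1=CCC2(CC1)OCCO2 | intermediate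
11 | (S)-spiro lactone (seven-membered (Z)-enoate aryl lactone spiro-fused at C9a to the cyclohexene ketal, di-Boc) | O=C1/C=C\[C@]2(C=CC3(CC2)OCCO3)c2cc(/C=C\C(=O)NCCCN(C(=O)OC(C)(C)C)CCCCNC(=O)OC(C)(C)C)ccc2O1 | intermediate
12 | amino enone lactone (free diamine, C7 ketone, C5a=C6 enone, lactone intact; not isolated) | O=C1/C=C\[C@]2(C=CC(=O)CC2)c2cc(/C=C\C(=O)NCCCNCCCCN)ccc2O1 | intermediate
13 | phenol enone macrolactam (20-membered lactam closed, free phenol, enone; not isolated) | O=C1/C=C\[C@]2(C=CC(=O)CC2)c2cc(ccc2O)/C=C\C(=O)NCCCNCCCCN1 | intermediate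
14 | cis-fused macrocyclic keto lactam (5aR,9aS), C7 ketone | O=C1/C=C\[C@]23CCC(=O)C[C@H]2Oc2ccc(cc23)/C=C\C(=O)NCCCNCCCCN1 | intermediate
15 | CNP0243477.1 (5aR,7R,9aS) | O=C1/C=C\[C@]23CC[C@@H](O)C[C@H]2Oc2ccc(cc23)/C=C\C(=O)NCCCNCCCCN1 | target

Total step count: 8
Longest linear sequence: 8 steps (1/2 → 3 → 5 → 7 → 8 → 10 → 11 → 14 → 15)

Steps most likely to fail

1. Step 6. The chiral ligand sits far from the alkene across a seven-membered transition state, so enantioface discrimination in the migratory insertion may be weak; palladium hydride formed on elimination may also erode the Z-cinnamamide. Fallback (symmetrise, then desymmetrise; sets out from 10, returns at 14): 10 is cyclised with an achiral catalyst (Pd(OAc)2, PPh3, Ag2CO3, DMA) to the racemic spiro lactone ketal F1. PPTS in wet acetone unmasks the racemic enone lactone F2. IBX in DMSO at 70 °C dehydrogenates it to the achiral cross-conjugated spirodienone lactone F3. A copper hydride desymmetrising conjugate reduction of one enantiotopic enone arm (Cu(OAc)2, (S,S)-Ph-BPE, (EtO)2MeSiH, t-BuOH, toluene, −25 °C; enone reduced in preference to the hindered lactone enoate) should give the (S)-enone lactone F4. F4 is the di-Boc form of 12 and is converted into 14 under the acid-then-base conditions of step 7.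

2. Step 7. At the dilution needed, intermolecular aminolysis (oligomers), acylation at the central NH, or reversible conjugate addition of the liberated amines to the enone may outrun the ring expansion. Fallback (furan closure decoupled from macrocyclisation, conventional macrolactamisation; sets out from 11, returns at 14): LiOH in THF/H2O at 0 °C saponifies the aryl lactone of 11 to the phenol (Z)-acrylic acid F5, with ketal and Boc groups intact. TFA/H2O followed by aqueous NaHCO3 removes Boc groups and ketal and lets the phenol close the dihydrofuran by oxa-Michael addition, giving the cis-fused amino acid F6. F6 is cyclised through its acyl azide (DPPA, NaHCO3, DMF, 1 mM, 0 °C), an activation that favours primary over secondary amino groups, to give 14.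

3. Step 8. Hydride delivery from the wrong face of the cyclohexanone would give the C7 epimer, and the basic reagent may trigger retro-oxa-Michael opening. Fallback (catalyst control in place of substrate control; sets out from 14, returns at 15): 14 is reduced with a ketoreductase chosen from a stereocomplementary enzyme panel (NADPH recycling with glucose dehydrogenase, aqueous buffer pH 7, DMSO co-solvent, 30 °C); the enzyme dictates the carbonyl face and leaves the acrylamides and the amine untouched. No new compound arises.

Further compounds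
F1 | step 6 | racemic spiro lactone ketal (racemate of 11) | O=C1/C=C\C2(C=CC3(CC2)OCCO3)c2cc(/C=C\C(=O)NCCCN(C(=O)OC(C)(C)C)CCCCNC(=O)OC(C)(C)C)ccc2O1
F2 | step 6 | racemic enone lactone (di-Boc) | O=C1/C=C\C2(C=CC(=O)CC2)c2cc(/C=C\C(=O)NCCCN(C(=O)OC(C)(C)C)CCCCNC(=O)OC(C)(C)C)ccc2O1
F3 | step 6 | achiral spirodienone lactone (di-Boc) | O=C1/C=C\C2(C=CC(=O)C=C2)c2cc(/C=C\C(=O)NCCCN(C(=O)OC(C)(C)C)CCCCNC(=O)OC(C)(C)C)ccc2O1
F4 | step 6 | (S)-enone lactone (di-Boc form of 12) | O=C1/C=C\[C@]2(C=CC(=O)CC2)c2cc(/C=C\C(=O)NCCCN(C(=O)OC(C)(C)C)CCCCNC(=O)OC(C)(C)C)ccc2O1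
F5 | step 7 | phenol (Z)-acrylic acid (ketal and di-Boc intact) | OC(=O)/C=C\[C@]1(C=CC2(CC1)OCCO2)c1cc(/C=C\C(=O)NCCCN(C(=O)OC(C)(C)C)CCCCNC(=O)OC(C)(C)C)ccc1O
F6 | step 7 | cis-fused keto amino acid (free diamine, dihydrofuran closed) | OC(=O)/C=C\[C@]12CCC(=O)C[C@H]1Oc1ccc(cc12)/C=C\C(=O)NCCCNCCCCN
F0 | step 8 | none | none
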